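The target is a meso dimer: two mirror-image cyclohexane rings (ring A, ring B), each a cis β-hydroxy ketone with quaternary C1 next to carbinol C2, joined through Z-alkylidenes at C3 by a four-carbon chain. Everything rests on disconnecting the C1–C6 ring bond of each ring. The key step, a two-fold intramolecular Fráter–Seebach alkylation, exploits the 1,3-relationship of the C2 oxygen and the C1 carbonyl: the tetralithio derivative of an acyclic meso bis(β-hydroxy ester) bearing both Z-alkenes and two 3-chloropropyl arms closes both rings at once, each C2 alkoxide relaying its configuration to C1 through a lithium chelate. The heterochiral carbinols come from two successive Evans aldols with enantiomeric auxiliaries; the prenyl ketones are installed last.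

Key step: step 8

Remark on ring numbering: C1 is the quaternary carbon, C2 the carbinol carbon, C3 the alkylidene-bearing carbon, and C4–C6 the three ring CH2 groups, with C6 bonded to C1.

Assumption: butanedial is taken as commercial; it is sold as an aqueous solution and would be extracted, dried and distilled just before use.

Step 1
Reactants: 1 methyl bis(2,2,2-trifluoroethyl)phosphonoacetate; 2 1-bromo-3-chloropropane
Product: 4 methyl 2-[bis(2,2,2-trifluoroethoxy)phosphoryl]-5-chloropentanoate (racemic), via sodium carbanion of the phosphonoacetate 3 (not isolated)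
Conditions: NaH (0.95 equiv), DMF, 0 °C; then 2 (3 equiv), 0 °C → rt
Reagents that add atoms: none
Why: Malonate-type SN2 alkylation of the stabilised phosphonoacetate carbanion should take place only at the bromide end of 2, and the excess of 2 with a slight deficit of base limits dialkylation; the new stereocenter is racemic and is erased in step 2.

Step 2
Reactants: 4 methyl 2-[bis(2,2,2-trifluoroethoxy)phosphoryl]-5-chloropentanoate; 5 butanedial
Product: 7 dimethyl (2Z,6Z)-2,7-bis(3-chloropropyl)octa-2,6-dienedioate, via potassium carbanion of the phosphonate 6 (not isolated)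
Conditions: 4 (2.3 equiv), KN(SiMe3)2, 18-crown-6, THF, −78 °C; then 5, −78 °C
Reagents that add atoms: none
Why: Two-fold Still–Gennari olefination: the electron-poor trifluoroethyl phosphonate under dissociating conditions eliminates kinetically to the Z-trisubstituted enoate, which places each ester carbon (the future C2) cis to the central chain, as the exocyclic alkenes of the target require.

Step 3
Reactants: 7 dimethyl (2Z,6Z)-2,7-bis(3-chloropropyl)octa-2,6-dienedioate
Product: 8 (2Z,6Z)-2,7-bis(3-chloropropyl)octa-2,6-diene-1,8-diol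
Conditions: i-Bu2AlH (5 equiv), CH2Cl2, −78 °C; aq. potassium sodium tartrate
Reagents that add atoms: none
Why: 1,2-Reduction of the enoates by i-Bu2AlH at low temperature should give the bis-allylic alcohol without touching the alkyl chlorides or the alkene geometry.

Step 4
Reactants: 8 (2Z,6Z)-2,7-bis(3-chloropropyl)octa-2,6-diene-1,8-diol
Product: 9 (2Z,6Z)-2,7-bis(3-chloropropyl)octa-2,6-dienedial
Conditions: Dess–Martin periodinane, NaHCO3, CH2Cl2, 0 °C; used at once
Reagents that add atoms: none
Why: Buffered Dess–Martin oxidation is neutral and fast, so the Z-enals, which are the less stable geometric isomers, should form without isomerisation if used directly.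

Step 5
Reactants: 9 (2Z,6Z)-2,7-bis(3-chloropropyl)octa-2,6-dienedial; 10 (R)-4-benzyl-3-propionyloxazolidin-2-one
Product: 12 (4R)-4-benzyl-3-[(2R,3R,4Z,8Z)-4,9-bis(3-chloropropyl)-3-hydroxy-2-methyl-10-oxodeca-4,8-dienoyl]oxazolidin-2-one, via dibutylboron Z-enolate 11 (not isolated)
Conditions: 10 (1 equiv), Bu2BOTf, iPr2NEt, CH2Cl2, 0 °C; then 9 (3 equiv), −78 → −20 °C; pH 7 phosphate buffer, MeOH (no peroxide)
Reagents that add atoms: none
Why: Evans syn aldol: the Z-boron enolate 11 adds through a Zimmerman–Traxler chair in which the (R)-benzyl auxiliary fixes the enolate face, setting the carbinol (3R, the future ring A C2) and the adjacent methine (2R, erased in step 8), while the excess of 9, which is recovered, keeps the reaction at mono-addition.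

Step 6
Reactants: 12 the mono-aldol adduct; 13 (S)-4-benzyl-3-propionyloxazolidin-2-one
Product: 15 heterochiral bis-aldol adduct (2R,3R,4Z,8Z,10S,11S) carrying the (R)-auxiliary at C1 and the (S)-auxiliary at C12, via dibutylboron Z-enolate 14 (not isolated)
Conditions: 13 (2.5 equiv), Bu2BOTf, iPr2NEt, CH2Cl2, 0 °C; then 12, −78 → 0 °C; pH 7 phosphate buffer, MeOH
Reagents that add atoms: none
Why: The same Evans syn aldol with the enantiomeric auxiliary sets the second carbinol (10S, the future ring B C2) under pure reagent control, the two ends being too far apart to influence each other, so that the bis-adduct should be the heterochiral, meso-configured compound; the extra enolate covers the free hydroxyl of 12.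

Step 7
Reactants: 15 the heterochiral bis-aldol adduct
Product: 16 dimethyl (2R,3R,4Z,8Z,10S,11S)-4,9-bis(3-chloropropyl)-3,10-dihydroxy-2,11-dimethyldodeca-4,8-dienedioate (meso)
Conditions: NaOMe (0.5 equiv), MeOH–CH2Cl2, 0 °C
Reagents that add atoms: methanol, CO (delivered as sodium methoxide, C[O-].[Na+])
Why: Methoxide attacks the exocyclic imide carbonyl of each N-acyloxazolidinone (transesterification) and releases both auxiliaries, the carbinol centers being untouched and the methine centers being irrelevant.

Step 8
Reactants: 16 the meso bis(β-hydroxy methyl ester)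
Product: 18 meso dimethyl 3,3'-[(1Z,4Z)-butane-1,4-diylidene]bis(2-hydroxy-1-methylcyclohexane-1-carboxylate) with ring A (1R,2S) and ring B (1S,2R), via tetralithio bis-enolate bis-alkoxide 17 (not isolated)
Conditions: LiN(iPr)2 (4.6 equiv), THF, −78 → −30 °C; then DMPU, −30 °C → rt; aq. NH4Cl
Reagents that add atoms: none
Why: LiN(iPr)2 removes the hydroxyl proton and the C1–H at each end, giving twice in one molecule the chelated enolate–alkoxide pair of a Fráter–Seebach dianion (17), and each enolate carbon C1 then displaces the chloride at C6 of its own arm by SN2. The closest known reaction type is the Fráter–Seebach α-alkylation of β-hydroxy ester dianions, run here intramolecularly and in two directions. Each cyclohexane closes in a 6-exo-tet mode with the enolate double bond exocyclic to the new ring. Each quaternary C1 is controlled by its own C2: because the arm hangs from C2, C1 must attack in a chair in which the C2–O bond lies near the enolate plane on the side of the enolate oxygen (one lithium bridging both oxygens), with the C2–H turned toward the C1 methyl and toward the cis chain of the Z-alkene (no allylic strain); this puts the ester cis to the C2 oxygen and the methyl trans, whereas the other enolate face would push the alkoxide against the C1 methyl and break the chelate. The step needs C-alkylation to beat O-alkylation by the C2 alkoxide (closure to a tetrahydropyran) and each enolate to take its own arm; the much higher nucleophilicity of the ester enolate carbon compared with a chelated lithium alkoxide, and the six-membered transition state, should secure both. Since the two C2 centers were set with opposite configuration, the product should be the meso diester.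

Step 9
Reactants: 18 the meso bicyclic diol diester
Product: 19 bis(triethylsilyl) ether of 18
Conditions: Et3SiOTf, 2,6-lutidine, CH2Cl2, −78 → 0 °C
Reagents that add atoms: triethylsilyl trifluoromethanesulfonate, CC[Si](CC)(CC)OS(=O)(=O)C(F)(F)F
Why: Silylation of the hindered secondary alcohols with the reactive silyl triflate (standard protection) masks both C2 hydroxyls against the later oxidations without affecting any stereocenter.

Step 10
Reactants: 19 the bis(triethylsilyl) ether diester
Product: 20 bis(hydroxymethyl) compound (each CO2Me reduced to CH2OH)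
Conditions: i-Bu2AlH (6 equiv), CH2Cl2, −78 → 0 °C; aq. potassium sodium tartrate
Reagents that add atoms: none
Why: Exhaustive i-Bu2AlH reduction of the neopentyl methyl esters should give the primary alcohols, the silyl ethers and alkenes being inert.

Step 11
Reactants: 20 the bis(hydroxymethyl) compound
Product: 21 bis-aldehyde (each CH2OH oxidised to CHO)
Conditions: Dess–Martin periodinane, NaHCO3, CH2Cl2, rt
Reagents that add atoms: none
Why: Dess–Martin oxidation of the neopentyl primary alcohols gives the aldehydes, which have no α-hydrogen and so cannot epimerise.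

Step 12
Reactants: 21 the bis-aldehyde; 22 1-chloro-3-methylbut-2-ene (prenyl chloride)
Product: 24 bis(homoallylic alcohol) with each CHO converted to CH(OH)CH2CH=CMe2 (mixture at the new carbinols), via prenylbarium chloride 23 (not isolated)
Conditions: BaI2, Li(C12H10) (lithium biphenylide, stock solution), THF, rt; 22 (3 equiv), −78 °C; then 21, −78 °C; aq. NH4Cl at −78 °C
Reagents that add atoms: none
Why: Yamamoto allylbarium addition: prenylbarium chloride 23 adds to aldehydes through its unsubstituted α-carbon, giving the linear homoallylic alcohols; the two new carbinol centers form as a mixture and are removed by oxidation in step 13.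

Step 13
Reactants: 24 the bis(homoallylic alcohol)
Product: 25 bis(triethylsilyl) ether of the target
Conditions: Dess–Martin periodinane, NaHCO3, CH2Cl2, 0 °C → rt
Reagents that add atoms: none
Why: Buffered Dess–Martin oxidation converts the homoallylic alcohols into the β,γ-unsaturated ketones under neutral conditions that should not move the double bonds into conjugation.

Step 14
Reactants: 25 the bis(triethylsilyl) ether of the target
Product: 26 CNP0297042.2
Conditions: HF·pyridine, pyridine, THF, 0 °C → rt
Reagents that add atoms: none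
Why: Buffered HF·pyridine cleaves the triethylsilyl ethers under mildly acidic conditions, avoiding the base that would trigger retro-aldol cleavage of the β-hydroxy ketones or conjugation of the β,γ-enones.

Compound list
1 | methyl bis(2,2,2-trifluoroethyl)phosphonoacetate | COC(=O)CP(=O)(OCC(F)(F)F)OCC(F)(F)F | starting material
2 | 1-bromo-3-chloropropane | ClCCCBr | starting material
3 | sodium carbanion of 1 | [Na+].COC(=O)[CH-]P(=O)(OCC(F)(F)F)OCC(F)(F)F | intermediate
4 | methyl 2-[bis(2,2,2-trifluoroethoxy)phosphoryl]-5-chloropentanoate (racemic) | COC(=O)C(CCCCl)P(=O)(OCC(F)(F)F)OCC(F)(F)F | intermediate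
5 | butanedial (succinaldehyde) | O=CCCC=O | starting material
6 | potassium carbanion of 4 | [K+].COC(=O)[C-](CCCCl)P(=O)(OCC(F)(F)F)OCC(F)(F)F | intermediate
7 | dimethyl (2Z,6Z)-2,7-bis(3-chloropropyl)octa-2,6-dienedioate | COC(=O)/C(CCCCl)=C\CC/C=C(/CCCCl)C(=O)OC | intermediate
8 | (2Z,6Z)-2,7-bis(3-chloropropyl)octa-2,6-diene-1,8-diol | OC/C(CCCCl)=C\CC/C=C(/CCCCl)CO | intermediate
9 | (2Z,6Z)-2,7-bis(3-chloropropyl)octa-2,6-dienedial | O=C/C(CCCCl)=C\CC/C=C(/CCCCl)C=O | intermediate
10 | (R)-4-benzyl-3-propionyloxazolidin-2-one | CCC(=O)N1[C@H](Cc2ccccc2)COC1=O | starting material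
11 | dibutylboron Z-enolate of 10 | CCCCB(CCCC)O/C(=C\C)N1[C@H](Cc2ccccc2)COC1=O | intermediate
12 | (4R)-4-benzyl-3-[(2R,3R,4Z,8Z)-4,9-bis(3-chloropropyl)-3-hydroxy-2-methyl-10-oxodeca-4,8-dienoyl]oxazolidin-2-one | O=C(N1[C@H](Cc2ccccc2)COC1=O)[C@H](C)[C@@H](O)/C(CCCCl)=C\CC/C=C(/CCCCl)C=O | intermediate
13 | (S)-4-benzyl-3-propionyloxazolidin-2-one | CCC(=O)N1[C@@H](Cc2ccccc2)COC1=O | starting material
14 | dibutylboron Z-enolate of 13 | CCCCB(CCCC)O/C(=C\C)N1[C@@H](Cc2ccccc2)COC1=O | intermediate
15 | (4R)-4-benzyl-3-[(2R,3R,4Z,8Z,10S,11S)-12-[(4S)-4-benzyl-2-oxooxazolidin-3-yl]-4,9-bis(3-chloropropyl)-3,10-dihydroxy-2,11-dimethyl-12-oxododeca-4,8-dienoyl]oxazolidin-2-one | O=C(N1[C@H](Cc2ccccc2)COC1=O)[C@H](C)[C@@H](O)/C(CCCCl)=C\CC/C=C(/CCCCl)[C@@H](O)[C@H](C)C(=O)N1[C@@H](Cc2ccccc2)COC1=O | intermediate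
16 | dimethyl (2R,3R,4Z,8Z,10S,11S)-4,9-bis(3-chloropropyl)-3,10-dihydroxy-2,11-dimethyldodeca-4,8-dienedioate (meso) | COC(=O)[C@H](C)[C@@H](O)/C(CCCCl)=C\CC/C=C(/CCCCl)[C@@H](O)[C@H](C)C(=O)OC | intermediate
17 | tetralithio derivative of 16 (two ester enolates with OLi cis to the carbinol carbon, two alkoxides) | [Li+].[Li+].[Li+].[Li+].[O-]/C(OC)=C(/C)[C@@H]([O-])/C(CCCCl)=C\CC/C=C(/CCCCl)[C@@H]([O-])/C(C)=C(\[O-])OC | intermediate
18 | meso dimethyl 3,3'-[(1Z,4Z)-butane-1,4-diylidene]bis(2-hydroxy-1-methylcyclohexane-1-carboxylate); ring A (1R,2S,3Z), ring B (1S,2R,3Z); OH cis to CO2Me in each ring | COC(=O)[C@]1(C)CCC/C(=C/CC/C=C2/CCC[C@](C)(C(=O)OC)[C@@H]2O)[C@@H]1O | intermediate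
19 | bis(triethylsilyl) ether of 18 (configuration unchanged) | COC(=O)[C@]1(C)CCC/C(=C/CC/C=C2/CCC[C@](C)(C(=O)OC)[C@@H]2O[Si](CC)(CC)CC)[C@@H]1O[Si](CC)(CC)CC | intermediate
20 | bis(hydroxymethyl) analogue of 19 (CH2OH in place of each CO2Me, cis to OSiEt3; meso) | OC[C@]1(C)CCC/C(=C/CC/C=C2/CCC[C@](C)(CO)[C@@H]2O[Si](CC)(CC)CC)[C@@H]1O[Si](CC)(CC)CC | intermediate
21 | bis-aldehyde (CHO in place of each CO2Me of 19; meso) | O=C[C@]1(C)CCC/C(=C/CC/C=C2/CCC[C@](C)(C=O)[C@@H]2O[Si](CC)(CC)CC)[C@@H]1O[Si](CC)(CC)CC | intermediate
22 | 1-chloro-3-methylbut-2-ene (prenyl chloride) | CC(C)=CCCl | starting material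
23 | prenylbarium chloride | CC(C)=CC[Ba]Cl | intermediate
24 | bis(homoallylic alcohol): 1-hydroxy-4-methylpent-3-enyl group on each C1, new carbinols as a mixture, ring centers as in 19 | CC(C)=CCC(O)[C@]1(C)CCC/C(=C/CC/C=C2/CCC[C@](C)(C(O)CC=C(C)C)[C@@H]2O[Si](CC)(CC)CC)[C@@H]1O[Si](CC)(CC)CC | intermediate
25 | bis(triethylsilyl) ether of the target (4-methylpent-3-enoyl group on each C1) | CC(C)=CCC(=O)[C@]1(C)CCC/C(=C/CC/C=C2/CCC[C@](C)(C(=O)CC=C(C)C)[C@@H]2O[Si](CC)(CC)CC)[C@@H]1O[Si](CC)(CC)CC | intermediate
26 | CNP0297042.2: 1-[(1R,2S,3Z)-2-hydroxy-3-{4-[(1Z,2R,3S)-2-hydroxy-3-methyl-3-(4-methylpent-3-enoyl)cyclohexylidene]butylidene}-1-methylcyclohexyl]-4-methylpent-3-en-1-one (meso) | CC(C)=CCC(=O)[C@]1(C)CCC/C(=C/CC/C=C2/CCC[C@](C)(C(=O)CC=C(C)C)[C@@H]2O)[C@@H]1O | target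

Total step count: 14. Longest linear sequence: 14 steps (1 → 26).

Steps most likely to fail

Step 8 (key step). The displacement of a primary chloride by the hindered, tetrasubstituted enolate may be slow. O-alkylation by the C2 alkoxide, decay of the tetraanion on warming, or closure of only one ring could then compete. The fallback sets out from 16: halide exchange (NaI, butan-2-one, reflux) should give the bis-iodide F1. Its tetraanion (LiN(iPr)2, THF, −78 → −30 °C, no polar cosolvent) should close both rings well below the temperature at which a lithium alkoxide alkylates. The fallback comes back to the route at 18.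

Step 5. The mono-aldol on a symmetric dialdehyde is statistical, so over-addition to the homochiral bis-adduct, incomplete conversion and loss of Z geometry in the excess enal during recovery may erode the material balance. The fallback sets out from diol 8 and differentiates the two ends before any aldehyde is made. Monosilylation through the mono-alkoxide (NaH 1 equiv, t-BuMe2SiCl, THF) gives the mono-silyl ether F2. Dess–Martin oxidation gives the mono-aldehyde F3. The Evans aldol with enolate 11 gives the silyl-protected adduct F4. HF·pyridine gives the hydroxy imide F5. Chemoselective oxidation of the primary allylic alcohol (TEMPO, PhI(OAc)2, CH2Cl2) comes back to the route at 12.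

Step 12. The prenyl metal may attack through its substituted γ-terminus (reverse prenylation) or fail to add to the neopentyl aldehydes, and the barium alkoxides may induce silyl migration from the C2 oxygen. The fallback sets out from 21 and uses a sulfone-stabilised prenyl anion, which reacts at its α-carbon. Lithiated 3-methylbut-2-enyl phenyl sulfone (CC(C)=CCS(=O)(=O)c1ccccc1; n-BuLi, THF, −78 °C) gives the bis(β-hydroxy sulfone) F6. Dess–Martin oxidation gives the bis(β-keto sulfone) F7. Reductive desulfonylation (SmI2, THF–MeOH, −78 °C) with kinetic α-protonation of the dienolate comes back to the route at 25, bypassing 24.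

Further compounds
F1 | step 8 | dimethyl (2R,3R,4Z,8Z,10S,11S)-3,10-dihydroxy-4,9-bis(3-iodopropyl)-2,11-dimethyldodeca-4,8-dienedioate | COC(=O)[C@H](C)[C@@H](O)/C(CCCI)=C\CC/C=C(/CCCI)[C@@H](O)[C@H](C)C(=O)OC
F2 | step 5 | (2Z,6Z)-8-(tert-butyldimethylsilyloxy)-2,7-bis(3-chloropropyl)octa-2,6-dien-1-ol | CC(C)(C)[Si](C)(C)OC/C(CCCCl)=C\CC/C=C(/CCCCl)CO
F3 | step 5 | (2Z,6Z)-8-(tert-butyldimethylsilyloxy)-2,7-bis(3-chloropropyl)octa-2,6-dienal | CC(C)(C)[Si](C)(C)OC/C(CCCCl)=C\CC/C=C(/CCCCl)C=O
F4 | step 5 | (4R)-4-benzyl-3-[(2R,3R,4Z,8Z)-10-(tert-butyldimethylsilyloxy)-4,9-bis(3-chloropropyl)-3-hydroxy-2-methyldeca-4,8-dienoyl]oxazolidin-2-one | O=C(N1[C@H](Cc2ccccc2)COC1=O)[C@H](C)[C@@H](O)/C(CCCCl)=C\CC/C=C(/CCCCl)CO[Si](C)(C)C(C)(C)C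
F5 | step 5 | (4R)-4-benzyl-3-[(2R,3R,4Z,8Z)-4,9-bis(3-chloropropyl)-3,10-dihydroxy-2-methyldeca-4,8-dienoyl]oxazolidin-2-one | O=C(N1[C@H](Cc2ccccc2)COC1=O)[C@H](C)[C@@H](O)/C(CCCCl)=C\CC/C=C(/CCCCl)CO
F6 | step 12 | bis(β-hydroxy sulfone): 1-hydroxy-4-methyl-2-(phenylsulfonyl)pent-3-enyl group on each C1 of the bis-silyl ether (mixture at the new centers) | CC(C)=CC(S(=O)(=O)c1ccccc1)C(O)[C@]2(C)CCC/C(=C/CC/C=C3/CCC[C@](C)(C(O)C(C=C(C)C)S(=O)(=O)c4ccccc4)[C@@H]3O[Si](CC)(CC)CC)[C@@H]2O[Si](CC)(CC)CC
F7 | step 12 | bis(β-keto sulfone): 4-methyl-2-(phenylsulfonyl)pent-3-enoyl group on each C1 of the bis-silyl ether | CC(C)=CC(S(=O)(=O)c1ccccc1)C(=O)[C@]2(C)CCC/C(=C/CC/C=C3/CCC[C@](C)(C(=O)C(C=C(C)C)S(=O)(=O)c4ccccc4)[C@@H]3O[Si](CC)(CC)CC)[C@@H]2O[Si](CC)(CC)CC
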